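A one-step picture, in which substrate and gas make product, is where two chemists start on this flask, but it leaves open how much gas stands in solution, and so they read the same run differently.

| flask | substrate | gas phase | remark | time |
|---|---|---|---|---|
| red | 0.11 M | 54 mM (held) | run made earlier |  |
| dusk | 0.25 M | 54 mM (held) |  | 25 h |
| winter | 0.40 M | 54 mM (held) |  | 25 h |
| autumn | 0.12 M | 54 mM (held) |  | 25 h |
| spring | 1.2 M | 54 mM (held) |  | 25 h |
| dawn | 1.5 M | 54 mM (held) |  | 25 h |

red run (percent of the substrate charged)

| time / h | product / % | substrate / % |
|---|---|---|
| 2.00 | 0.5 | 99.5 |
| 5.00 | 6.4 | 93.8 |
| 10.0 | 14.8 | 84.7 |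
| 25.0 | 39.3 | 60.9 |

(readings scatter by 0.5 percentage points)

- the numbers in the tables scatter with a standard deviation of 0.5 percentage points
- at the start none of the gas phase is in solution

1. all flasks from highest to lowest amount of product, in percent of the substrate charged, at 25 h (dusk / winter / autumn / spring / dawn)
2. the amount of product, in percent of the substrate charged of the flask you put first, at 25 h
3. the amount of product, in percent of the substrate charged of the flask you put last, at 25 h

The dispute concerns one concentration, [dissolved gas]. If the rate goes as [substrate] times [dissolved gas], a steady [dissolved gas] gives first order in substrate, while a [dissolved gas] falling in step with rising [substrate] gives zero order.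

The author of the forecast reads the red run in percent. Product climbs by 1.68 and then 1.63 points per hour, a straight line, and so “each should make about the same absolute amount”. That gives autumn > dusk > winter > spring > dawn, with 36% first and 2.9% last.

I take the logarithm of the substrate left instead. From 10.0 h to 25.0 h its slope is 0.0220 h⁻¹, and from 5.00 h to 10.0 h it is 0.0204 h⁻¹. This is the fractional rate, the share of the substrate present that reacts in an hour, usually called a pseudo-first-order constant. With this scatter, the red run fits both readings, so it cannot part us.

The fractional rate can, though. On my view it stays the same, so autumn and dawn alike reach the red run's 39.3% by 25 h. On the forecast's view it is divided in dawn by the ratio of the charges, 13.6.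

The flask gives autumn > dusk > winter > spring > dawn, from 39.1% down to 17.7%. The forecast takes the order and the top, though dawn lies 15 percentage points above its figure, and my constant percent loses, missing dawn by 22 points. My view has its region around autumn, whose answer stays within 5 points down to at least 0.015 M of substrate and moves by that much at 0.304 M.

    gas phase ⇌ dissolved gas, rate k1*(csat - [dissolved gas]) (kL = 0.300 h⁻¹)
    substrate + dissolved gas → product (k = 0.560 M⁻¹ h⁻¹)
    dissolved gas → decomposed reagent (k = 0.0300 h⁻¹)
    dissolved gas ⇌ dormant form (K = 10.0, k = 0.0290 h⁻¹)

In dawn, the reaction of substrate + dissolved gas to product reached the midpoint of its turnover up to 25 h at 12.7 h, while [dissolved gas] stood at 0.0143 M at 12.5 h and 0.0154 M at 25.0 h, and its mean fractional rate, 0.00778 h⁻¹, was 0.354 of the red run's. Read at 4.0 d, dawn holds [dissolved gas] of 0.0237 M, its mean fractional rate is 0.00997 h⁻¹, or 0.453 of the red run's, and product stands at 61.6%.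

The data are calculated from invented constants; scatter was added.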